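**Plan**

1. Rings are lettered A–F as in the SMILES (A = 2,4,6-trihydroxyphenyl end, F = 3,4,5-trihydroxyphenyl end; B/D carry ethers at C1 and C4, C/E at C1 and C6). The retrosynthesis cuts the 16 O–Me bonds, then all five Ar–O–Ar bonds on the side of the carbon flanked by two oxygens: A(C1)–O, C(C6)–O, E(C6)–O, and B(C4)–O / D(C4)–O inside one dyad.
2. Enabling feature: B(C4)–O–C(C1) and D(C4)–O–E(C1) are the same dyad. C1 of B/D (two ortho H, para to O4) can enter as a formyl carbon. C6 of C/E (ortho to O1 and O5, para to O3) is the most nucleophilic CH of that dyad.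
3. Forward: phenol 1 (rings C, E, F) and bromoaldehyde 2 (rings B, D) give the dyad aldehyde; iodination at C6 gives dyad iodide 4, which is used twice.
4. The chain is joined from F to A: 1 + 4 → D–E–F aldehyde; CHO → OH (Baeyer–Villiger); + 4 → B–C–D–E–F aldehyde; CHO → OH; + ring A iodide; 16-fold O-demethylation.
5. The formyl group deactivates its ring during iodination, keeps the next phenol masked (no self-condensation), and is then converted into the chain oxygen.
6. Stereochemistry: nothing to set; the target has no stereocentre.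

Key step: step 5

Remark: the target is achiral (no stereocentre, freely rotating diaryl ether axes), so "single enantiomer" is met by the constitution alone.

**Route**

Step 1
Reactants: 1 3,4,5-trimethoxyphenol; 2 4-bromo-3,5-dimethoxybenzaldehyde
Product: 3 3,5-dimethoxy-4-(3,4,5-trimethoxyphenoxy)benzaldehyde (dyad aldehyde)
Conditions: CuI (10 mol%), picolinic acid (20 mol%), K3PO4, DMSO, 90 °C, Ar
Reagents that add atoms: none
Why: Ullmann-type Cu-catalysed diaryl ether synthesis between an unhindered, electron-rich phenol and an aryl bromide activated by its para-formyl group should form the doubly ortho-flanked C4–O ether of rings B/D on small, cheap partners.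

Step 2
Reactants: 3 dyad aldehyde
Product: 4 4-(2-iodo-3,4,5-trimethoxyphenoxy)-3,5-dimethoxybenzaldehyde (dyad iodide)
Conditions: NIS (1.05 equiv), TFA (10 mol%), MeCN, 0 °C to rt, dark
Reagents that add atoms: N-iodosuccinimide, O=C1CCC(=O)N1I
Why: Electrophilic aromatic iodination should go to the CH of the trimethoxyphenoxy ring that is ortho to the ether oxygen, ortho to one methoxy and para to another, because the CH of the other ring has only two donors and lies ortho to the formyl group; the two ortho positions are equivalent, so one mono-iodide results.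

Step 3
Reactants: 1 3,4,5-trimethoxyphenol; 4 dyad iodide
Product: 5 3,5-dimethoxy-4-[3,4,5-trimethoxy-2-(3,4,5-trimethoxyphenoxy)phenoxy]benzaldehyde (D–E–F aldehyde)
Conditions: 1 (1.5 equiv), CuI (20 mol%), picolinic acid (40 mol%), K3PO4, DMSO, 100 °C, Ar
Reagents that add atoms: none
Why: Ullmann-type Cu-catalysed C–O coupling of the unhindered phenol with the aryl iodide should place ring F on C6 of ring E, the site being fixed by the iodine and self-condensation being excluded because 4 has no free OH.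

Step 4
Reactants: 5 D–E–F aldehyde
Product: 7 3,5-dimethoxy-4-[3,4,5-trimethoxy-2-(3,4,5-trimethoxyphenoxy)phenoxy]phenol (D–E–F phenol), via DEF aryl formate 6 (not isolated)
Conditions: mCPBA, CH2Cl2, 0 °C to rt; aq. NaHCO3 wash; then K2CO3 (cat.), MeOH, rt
Reagents that add atoms: mCPBA (3-chloroperoxybenzoic acid), O=C(OO)c1cccc(Cl)c1
Why: Baeyer–Villiger (Dakin-type) oxidation with migration of the electron-rich 4-aryloxy-3,5-dimethoxyphenyl group should give the formate, and its methanolysis frees the only phenol of the molecule once the peracid has been removed.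

Step 5
Reactants: 7 D–E–F phenol; 4 dyad iodide
Product: 8 4-[2-[3,5-dimethoxy-4-[3,4,5-trimethoxy-2-(3,4,5-trimethoxyphenoxy)phenoxy]phenoxy]-3,4,5-trimethoxyphenoxy]-3,5-dimethoxybenzaldehyde (B–C–D–E–F aldehyde)
Conditions: 4 (1.3 equiv), CuI (20 mol%), picolinic acid (40 mol%), K3PO4, DMSO, 100 °C, Ar
Reagents that add atoms: none
Why: Ullmann-type Cu(I)/Cu(III) C–O coupling: the phenoxide of 7 binds the copper picolinate, the C6–I bond of 4 adds oxidatively, and reductive elimination forms the C(C6)–O–D(C1) ether, so the second copy of the dyad is delivered in one operation and a trimer plus a dimer become the pentamer. The closest known reaction type is the copper/picolinic acid coupling of ortho-substituted aryl iodides with phenols, together with the classical Ullmann condensation of 2-halo-1,3-dialkoxybenzenes with methoxyphenols. No ring is closed and no stereocentre is formed. The step needs site selectivity (oxygen only at C6 of ring C) and chemoselectivity (one coupling, no self-condensation): the site is fixed by the iodine placed in step 2, 7 carries the only free OH and 4 the only C–I bond, and the formyl group of 4 keeps the next phenol oxygen masked until step 6. Protodeiodination of 4 would return 3, which can be fed back into step 2.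

Step 6
Reactants: 8 B–C–D–E–F aldehyde
Product: 10 4-[2-[3,5-dimethoxy-4-[3,4,5-trimethoxy-2-(3,4,5-trimethoxyphenoxy)phenoxy]phenoxy]-3,4,5-trimethoxyphenoxy]-3,5-dimethoxyphenol (B–C–D–E–F phenol), via BCDEF aryl formate 9 (not isolated)
Conditions: mCPBA, CH2Cl2, 0 °C to rt; aq. NaHCO3 wash; then K2CO3 (cat.), MeOH, rt
Reagents that add atoms: mCPBA (3-chloroperoxybenzoic acid), O=C(OO)c1cccc(Cl)c1
Why: The same Baeyer–Villiger oxidation and formate methanolysis as in step 4 should convert the formyl carbon of ring B into the phenol oxygen that will bridge to ring A, all other rings being fully etherified and without carbonyl groups.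

Step 7
Reactants: 10 B–C–D–E–F phenol; 11 2-iodo-1,3,5-trimethoxybenzene
Product: 12 hexadeca-O-methyl ether of the target (ring A = 2,4,6-trimethoxyphenyl)
Conditions: 11 (2 equiv), CuI (20 mol%), picolinic acid (40 mol%), K3PO4, DMSO, 110 °C, Ar
Reagents that add atoms: none
Why: Ullmann-type Cu-catalysed C–O coupling of the single, unhindered phenol with an excess of the 2,6-dimethoxy-flanked aryl iodide should close the chain with ring A on the A(C1)–O–B(C1) ether.

Step 8
Reactants: 12 hexadeca-O-methyl ether of the target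
Product: 13 target CNP0114537.0
Conditions: BBr3 (excess), CH2Cl2, −78 °C to rt, Ar; then degassed H2O, 0 °C
Reagents that add atoms: none
Why: Lewis-acid-mediated O-demethylation (bromide attack on the boron-activated methyl groups) should cleave all sixteen aryl methyl ethers while the five diaryl ether bonds, having no sp3 carbon on oxygen, stay intact; the polyphenol is to be handled without air.

**Compound list**

1 | 3,4,5-trimethoxyphenol | COc1cc(O)cc(OC)c1OC | starting material
2 | 4-bromo-3,5-dimethoxybenzaldehyde | COc1cc(C=O)cc(OC)c1Br | starting material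
3 | 3,5-dimethoxy-4-(3,4,5-trimethoxyphenoxy)benzaldehyde | COc1cc(C=O)cc(OC)c1Oc1cc(OC)c(OC)c(OC)c1 | intermediate
4 | 4-(2-iodo-3,4,5-trimethoxyphenoxy)-3,5-dimethoxybenzaldehyde | COc1cc(C=O)cc(OC)c1Oc1cc(OC)c(OC)c(OC)c1I | intermediate
5 | 3,5-dimethoxy-4-[3,4,5-trimethoxy-2-(3,4,5-trimethoxyphenoxy)phenoxy]benzaldehyde | COc1cc(C=O)cc(OC)c1Oc1cc(OC)c(OC)c(OC)c1Oc1cc(OC)c(OC)c(OC)c1 | intermediate
6 | 3,5-dimethoxy-4-[3,4,5-trimethoxy-2-(3,4,5-trimethoxyphenoxy)phenoxy]phenyl formate | COc1cc(OC=O)cc(OC)c1Oc1cc(OC)c(OC)c(OC)c1Oc1cc(OC)c(OC)c(OC)c1 | intermediate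
7 | 3,5-dimethoxy-4-[3,4,5-trimethoxy-2-(3,4,5-trimethoxyphenoxy)phenoxy]phenol | COc1cc(O)cc(OC)c1Oc1cc(OC)c(OC)c(OC)c1Oc1cc(OC)c(OC)c(OC)c1 | intermediate
8 | 4-[2-[3,5-dimethoxy-4-[3,4,5-trimethoxy-2-(3,4,5-trimethoxyphenoxy)phenoxy]phenoxy]-3,4,5-trimethoxyphenoxy]-3,5-dimethoxybenzaldehyde | COc1cc(C=O)cc(OC)c1Oc1cc(OC)c(OC)c(OC)c1Oc1cc(OC)c(Oc2cc(OC)c(OC)c(OC)c2Oc2cc(OC)c(OC)c(OC)c2)c(OC)c1 | intermediate
9 | 4-[2-[3,5-dimethoxy-4-[3,4,5-trimethoxy-2-(3,4,5-trimethoxyphenoxy)phenoxy]phenoxy]-3,4,5-trimethoxyphenoxy]-3,5-dimethoxyphenyl formate | COc1cc(OC=O)cc(OC)c1Oc1cc(OC)c(OC)c(OC)c1Oc1cc(OC)c(Oc2cc(OC)c(OC)c(OC)c2Oc2cc(OC)c(OC)c(OC)c2)c(OC)c1 | intermediate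
10 | 4-[2-[3,5-dimethoxy-4-[3,4,5-trimethoxy-2-(3,4,5-trimethoxyphenoxy)phenoxy]phenoxy]-3,4,5-trimethoxyphenoxy]-3,5-dimethoxyphenol | COc1cc(O)cc(OC)c1Oc1cc(OC)c(OC)c(OC)c1Oc1cc(OC)c(Oc2cc(OC)c(OC)c(OC)c2Oc2cc(OC)c(OC)c(OC)c2)c(OC)c1 | intermediate
11 | 2-iodo-1,3,5-trimethoxybenzene | COc1cc(OC)c(I)c(OC)c1 | starting material
12 | hexadeca-O-methyl ether of the target | COc1cc(OC)c(Oc2cc(OC)c(Oc3cc(OC)c(OC)c(OC)c3Oc3cc(OC)c(Oc4cc(OC)c(OC)c(OC)c4Oc4cc(OC)c(OC)c(OC)c4)c(OC)c3)c(OC)c2)c(OC)c1 | intermediate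
13 | CNP0114537.0 | Oc1cc(O)c(Oc2cc(O)c(Oc3cc(O)c(O)c(O)c3Oc3cc(O)c(Oc4cc(O)c(O)c(O)c4Oc4cc(O)c(O)c(O)c4)c(O)c3)c(O)c2)c(O)c1 | target

**Step count**

Total step count: 8.
Longest linear sequence: 8 steps (1 + 2 → 3 → 4 → 5 → 7 → 8 → 10 → 12 → 13); compound 4 enters twice (steps 3 and 5).

**Steps most likely to fail and fallbacks**

Step 5. Copper insertion into the C–I bond may be slow, because this bond is flanked by a methoxy group and a bulky 2,6-dimethoxyaryloxy group. Protodeiodination of 4, or phenoxide exchange at the formyl-activated C4 of its aldehyde ring, could then outrun the coupling of two large partners. The fallback is a formyl relay: ring C is brought in first as an ortho-formyl-activated bromide and ring B is attached afterwards. Setting out from 7, Ullmann coupling with commercial 2-bromo-3,4,5-trimethoxybenzaldehyde (O=Cc1cc(OC)c(OC)c(OC)c1Br; CuI, picolinic acid, K3PO4, DMSO, 90 °C) should give 2-[3,5-dimethoxy-4-[3,4,5-trimethoxy-2-(3,4,5-trimethoxyphenoxy)phenoxy]phenoxy]-3,4,5-trimethoxybenzaldehyde F1. Baeyer–Villiger oxidation (mCPBA, then K2CO3/MeOH) leads through the corresponding aryl formate F2 to 2-[3,5-dimethoxy-4-[3,4,5-trimethoxy-2-(3,4,5-trimethoxyphenoxy)phenoxy]phenoxy]-3,4,5-trimethoxyphenol F3. Ullmann coupling of F3 with the para-formyl-activated bromide 2 comes back to the route at 8.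

Step 3. The same slow oxidative addition at the doubly ortho-flanked C–I bond of 4 may occur, with loss of iodine before coupling. The fallback builds the E–F ether first on an activated bromide. Setting out from 1, Ullmann coupling with 2-bromo-3,4,5-trimethoxybenzaldehyde should give 3,4,5-trimethoxy-2-(3,4,5-trimethoxyphenoxy)benzaldehyde F4. Baeyer–Villiger oxidation leads through 3,4,5-trimethoxy-2-(3,4,5-trimethoxyphenoxy)phenyl formate F5 to 3,4,5-trimethoxy-2-(3,4,5-trimethoxyphenoxy)phenol F6. Ullmann coupling of F6 with 2 comes back to the route at 5.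

Step 7. The electron-rich, 2,6-dimethoxy-flanked iodide 11 may react sluggishly with the large pentamer phenol, so that the phenol decomposes by oxidation on prolonged heating. The fallback uses the formyl-activated bromide 2 as ring A, whose formyl carbon becomes the 4-OH of ring A. Setting out from 10, Ullmann coupling with 2 should give the ring-A formyl hexamer F7 (12 with CHO in place of the 4-OMe of ring A). Baeyer–Villiger oxidation leads through the aryl formate F8 to the hexamer phenol F9 (pentadeca-O-methyl ether of the target with free 4-OH on ring A). BBr3 demethylation of F9 comes back to the route at 13.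

**Further compounds**

F1 | step 5 | 2-[3,5-dimethoxy-4-[3,4,5-trimethoxy-2-(3,4,5-trimethoxyphenoxy)phenoxy]phenoxy]-3,4,5-trimethoxybenzaldehyde | O=Cc1cc(OC)c(OC)c(OC)c1Oc1cc(OC)c(Oc2cc(OC)c(OC)c(OC)c2Oc2cc(OC)c(OC)c(OC)c2)c(OC)c1
F2 | step 5 | 2-[3,5-dimethoxy-4-[3,4,5-trimethoxy-2-(3,4,5-trimethoxyphenoxy)phenoxy]phenoxy]-3,4,5-trimethoxyphenyl formate | O=COc1cc(OC)c(OC)c(OC)c1Oc1cc(OC)c(Oc2cc(OC)c(OC)c(OC)c2Oc2cc(OC)c(OC)c(OC)c2)c(OC)c1
F3 | step 5 | 2-[3,5-dimethoxy-4-[3,4,5-trimethoxy-2-(3,4,5-trimethoxyphenoxy)phenoxy]phenoxy]-3,4,5-trimethoxyphenol | Oc1cc(OC)c(OC)c(OC)c1Oc1cc(OC)c(Oc2cc(OC)c(OC)c(OC)c2Oc2cc(OC)c(OC)c(OC)c2)c(OC)c1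
F4 | step 3 | 3,4,5-trimethoxy-2-(3,4,5-trimethoxyphenoxy)benzaldehyde | O=Cc1cc(OC)c(OC)c(OC)c1Oc1cc(OC)c(OC)c(OC)c1
F5 | step 3 | 3,4,5-trimethoxy-2-(3,4,5-trimethoxyphenoxy)phenyl formate | O=COc1cc(OC)c(OC)c(OC)c1Oc1cc(OC)c(OC)c(OC)c1
F6 | step 3 | 3,4,5-trimethoxy-2-(3,4,5-trimethoxyphenoxy)phenol | Oc1cc(OC)c(OC)c(OC)c1Oc1cc(OC)c(OC)c(OC)c1
F7 | step 7 | ring-A formyl hexamer (12 with CHO in place of the 4-OMe of ring A) | COc1cc(C=O)cc(OC)c1Oc1cc(OC)c(Oc2cc(OC)c(OC)c(OC)c2Oc2cc(OC)c(Oc3cc(OC)c(OC)c(OC)c3Oc3cc(OC)c(OC)c(OC)c3)c(OC)c2)c(OC)c1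
F8 | step 7 | ring-A formate hexamer (12 with OCHO in place of the 4-OMe of ring A) | COc1cc(OC=O)cc(OC)c1Oc1cc(OC)c(Oc2cc(OC)c(OC)c(OC)c2Oc2cc(OC)c(Oc3cc(OC)c(OC)c(OC)c3Oc3cc(OC)c(OC)c(OC)c3)c(OC)c2)c(OC)c1
F9 | step 7 | pentadeca-O-methyl ether of the target with free 4-OH on ring A | COc1cc(O)cc(OC)c1Oc1cc(OC)c(Oc2cc(OC)c(OC)c(OC)c2Oc2cc(OC)c(Oc3cc(OC)c(OC)c(OC)c3Oc3cc(OC)c(OC)c(OC)c3)c(OC)c2)c(OC)c1
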